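**Plan**
- Retrosynthesis: cut the C15–O ester bond, then the C12–C13 bond (sp3–sp2 coupling), then return oxygen to C7 and cut the ring bonds C5–C10 and C8–C9 together as a [4+2], then C5=C6 (cross-metathesis) and C3–C4 (prenylboration), back to methyl geranate.
- Forward: methyl geranate gives C1–C3, C9–C11 and C20; a prenyl unit gives C4–C6 with the gem-dimethyl group; ethyl vinyl ketone gives C7, C8 and C17. One thermal intramolecular Diels–Alder reaction of the open-chain trienal then closes ring A and ring B together.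
- Enabling feature: the (E)-β-methyl enal C9=C10 (formyl = C11) is tied by the four sp3 carbons C1–C4 to the diene C5=C6–C7(OSi)=C8. The ring-fusion bond C5–C10 is therefore one of the two bonds of the cycloaddition, and the quaternary C4 pre-organises the tether.
- Stereochemistry: C3 from reagent-controlled prenylboration; C5, C9 and C10 from the cycloaddition (equatorial C3–OTBS on a chair tether, endo formyl, E enal); the 7-ene by trans-diaxial dehydration; 13E from an (E)-enol triflate.
- Endgame: B-alkyl Suzuki coupling for C12–C16, esterification with a C30 acid made from two C15 halves, global desilylation.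

Key step: step 7

Remark: ring carbons carry labdane numbers and the target is read as the ent-labdane (3R,5S,9R,10S,13E) with a 30-hydroxytriacontanoyl chain (carbonyl plus 29 CH2); the prenylborane from (−)-Ipc2BOMe is assumed to attack the aldehyde Si face as the parent allylborane does.

**Step 1**
Reactants: 1 methyl geranate [methyl (2E)-3,7-dimethylocta-2,6-dienoate]
Product: 3 methyl (2E)-3-methyl-6-oxohex-2-enoate, via secondary ozonide 2 (not isolated)
Conditions: O3 (1 equiv, Sudan Red 7B end point), CH2Cl2, −78 °C; then Me2S, −78 °C → rt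
Reagents that add atoms: ozone, [O-][O+]=O
Why: Selective ozonolysis with reductive work-up, in which the electron-rich trisubstituted 6,7-alkene should be consumed far faster than the ester-conjugated 2,3-alkene.

**Step 2**
Reactants: 3 methyl (2E)-3-methyl-6-oxohex-2-enoate
Product: 5 methyl (2E,6R)-6-hydroxy-3,7,7-trimethylnona-2,8-dienoate, via borinate ester 4 (not isolated)
Conditions: (−)-Ipc2BOMe, prenylMgCl, Et2O, −78 → 0 °C; then 3, −78 °C; then NaBO3·4H2O, THF/H2O, rt
Reagents that add atoms: prenylmagnesium chloride, CC(C)=CC[Mg]Cl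
Why: Brown prenylboration through a closed chair (Zimmerman–Traxler) transition state with allylic transposition should build the quaternary C4 and the vinyl group at once, the pinene-derived ligands directing attack to the aldehyde Si face to set the 6R carbinol (labdane C3) while the ester is inert at −78 °C.

**Step 3**
Reactants: 5 methyl (2E,6R)-6-hydroxy-3,7,7-trimethylnona-2,8-dienoate; 6 pent-1-en-3-one (ethyl vinyl ketone)
Product: 7 methyl (2E,6R,8E)-6-hydroxy-3,7,7-trimethyl-10-oxododeca-2,8-dienoate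
Conditions: RuCl2(H2IMes)(=CH-C6H4-2-O-i-Pr) (Hoveyda–Grubbs second-generation catalyst, 5 mol %), 6 (4 equiv), CH2Cl2, 40 °C
Reagents that add atoms: none
Why: Olefin cross-metathesis between a vinyl group that homodimerises slowly and an electron-poor enone partner should give the E enone, the trisubstituted enoate being inert to the catalyst.

**Step 4**
Reactants: 7 methyl (2E,6R,8E)-6-hydroxy-3,7,7-trimethyl-10-oxododeca-2,8-dienoate
Product: 8 methyl (2E,6R,8E,10Z)-6,10-bis(tert-butyldimethylsilyloxy)-3,7,7-trimethyldodeca-2,8,10-trienoate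
Conditions: TBSOTf (2.5 equiv), Et3N (4 equiv), CH2Cl2, −78 → 0 °C
Reagents that add atoms: tert-butyldimethylsilyl triflate, CC(C)(C)[Si](C)(C)OS(=O)(=O)C(F)(F)F
Why: Soft enolisation and O-silylation, in which the ethyl CH2 is the only enolisable position of the enone (C4 is quaternary), so the cross-conjugated 2-silyloxydiene should form as the Z enol ether (methyl outside) while the hindered carbinol is silylated in the same operation.

**Step 5**
Reactants: 8 methyl (2E,6R,8E,10Z)-6,10-bis(tert-butyldimethylsilyloxy)-3,7,7-trimethyldodeca-2,8,10-trienoate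
Product: 9 (2E,6R,8E,10Z)-6,10-bis(tert-butyldimethylsilyloxy)-3,7,7-trimethyldodeca-2,8,10-trien-1-ol
Conditions: i-Bu2AlH (2.2 equiv), CH2Cl2, −78 °C; aq. Rochelle salt
Reagents that add atoms: none
Why: Hydride reduction of the enoate to the allylic alcohol, which should leave the silyl ether and the silyl dienol ether untouched at low temperature.

**Step 6**
Reactants: 9 (2E,6R,8E,10Z)-6,10-bis(tert-butyldimethylsilyloxy)-3,7,7-trimethyldodeca-2,8,10-trien-1-ol
Product: 10 (2E,6R,8E,10Z)-6,10-bis(tert-butyldimethylsilyloxy)-3,7,7-trimethyldodeca-2,8,10-trienal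
Conditions: MnO2 (activated, excess), NaHCO3, CH2Cl2, rt
Reagents that add atoms: none
Why: Allylic oxidation with MnO2 is selective for the allylic alcohol and, buffered, mild enough to keep the 2E geometry and the enol ether.

**Step 7**
Reactants: 10 (2E,6R,8E,10Z)-6,10-bis(tert-butyldimethylsilyloxy)-3,7,7-trimethyldodeca-2,8,10-trienal
Product: 11 (3R,5S,8S,9R,10R)-3,7-bis(tert-butyldimethylsilyloxy)-12,13,14,15,16-pentanor-ent-labd-6-en-11-al
Conditions: toluene (0.01 M), BHT, 2,6-di-tert-butyl-4-methylpyridine (cat.), base-washed sealed tube, 160 °C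
Reagents that add atoms: none
Why: A thermal intramolecular [4+2] cycloaddition (type 1 intramolecular Diels–Alder reaction of a 1,7,9-decatriene) between the 2-silyloxydiene C5=C6–C7(OTBS)=C8 and the (E)-enal C9=C10 should form C5–C10 and C8–C9 in one concerted, suprafacial event, the closest precedent being the cyclisation of trienals and silyloxytrienes to trans-decalins. Ring A closes through the four-carbon tether C1–C4 in a chair-like array, so that C5–C10 becomes the ring fusion, and ring B is the new cyclohexene; the tether enforces this fused mode although the siloxy group polarises the diene towards C8, and the gem-dimethyl group at C4 favours the reactive rotamer. C9 and C10 follow from the E geometry of the enal (C20 methyl and formyl cis), the trans C5/C10 fusion from the endo orientation of the formyl group, and the absolute sense from C3, whose OTBS group sits equatorial on the chair tether and so ends cis to the C10 methyl. C8 arises from the Z enol ether with its methyl cis to the formyl group and is corrected in step 9. The step needs endo over exo approach and survival of the enol ether; the first rests on secondary overlap of the formyl group in a purely thermal reaction, the second on acid-free glass and the hindered pyridine.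

**Step 8**
Reactants: 11 (3R,5S,8S,9R,10R)-3,7-bis(tert-butyldimethylsilyloxy)-12,13,14,15,16-pentanor-ent-labd-6-en-11-al
Product: 12 (3R,5S,8S,9R,10S)-3,7-bis(tert-butyldimethylsilyloxy)-13,14,15,16-tetranor-ent-labda-6,11-diene
Conditions: Ph3PCH3Br, KN(SiMe3)2, THF, 0 °C; then 11, −78 → 0 °C
Reagents that add atoms: methyltriphenylphosphonium bromide, C[P+](c1ccccc1)(c1ccccc1)c1ccccc1.[Br-]
Why: Wittig methylenation of the hindered aldehyde, whose equatorial formyl group is already the stable C9 epimer, should proceed without touching the silyl enol ether.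

**Step 9**
Reactants: 12 (3R,5S,8S,9R,10S)-3,7-bis(tert-butyldimethylsilyloxy)-13,14,15,16-tetranor-ent-labda-6,11-diene
Product: 14 (3R,5S,8R,9R,10S)-3-(tert-butyldimethylsilyloxy)-13,14,15,16-tetranor-ent-labd-11-en-7-one, via 8-epi ketone 13 (not isolated)
Conditions: Bu4NF, AcOH, THF, 0 °C; then NaOMe (0.2 equiv), MeOH, rt
Reagents that add atoms: none
Why: Buffered fluoride cleavage of the silyl enol ether (protonation at C6) followed by methoxide equilibration through the C7/C8 enolate should place the C8 methyl equatorial and trans to the C9 vinyl group, the hindered C3 silyl ether surviving.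

**Step 10**
Reactants: 14 (3R,5S,8R,9R,10S)-3-(tert-butyldimethylsilyloxy)-13,14,15,16-tetranor-ent-labd-11-en-7-one
Product: 15 (3R,5S,7S,8R,9R,10S)-3-(tert-butyldimethylsilyloxy)-13,14,15,16-tetranor-ent-labd-11-en-7-ol
Conditions: Li[HB(s-Bu)3], THF, −78 °C; H2O
Reagents that add atoms: none
Why: The bulky hydride should attack the C7 carbonyl along the equatorial trajectory (steric approach control) and give the axial 7-alcohol, anti-periplanar to the axial H-8.

**Step 11**
Reactants: 15 (3R,5S,7S,8R,9R,10S)-3-(tert-butyldimethylsilyloxy)-13,14,15,16-tetranor-ent-labd-11-en-7-ol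
Product: 16 (3R,5S,9R,10R)-3-(tert-butyldimethylsilyloxy)-13,14,15,16-tetranor-ent-labda-7,11-diene
Conditions: Ph2S[OC(CF3)2Ph]2 (Martin sulfurane), CH2Cl2, rt
Reagents that add atoms: none
Why: Martin sulfurane dehydration by anti elimination from the axial alkoxysulfonium should remove the tertiary axial H-8 (more substituted alkene, and the axial H-6 lies under the axial methyl groups of C4 and C10) to give the 7-ene.

**Step 12**
Reactants: 17 ethyl acetoacetate
Product: 18 ethyl (2E)-3-(trifluoromethylsulfonyloxy)but-2-enoate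
Conditions: aq. Me4NOH, Tf2O, hexanes, 5 °C
Reagents that add atoms: triflic anhydride, O=S(=O)(OS(=O)(=O)C(F)(F)F)C(F)(F)F
Why: O-Sulfonylation of the non-chelated (tetramethylammonium) enolate, which prefers the extended geometry, should give the E enol triflate with the triflate trans to the ester.

**Step 13**
Reactants: 16 (3R,5S,9R,10R)-3-(tert-butyldimethylsilyloxy)-13,14,15,16-tetranor-ent-labda-7,11-diene; 18 ethyl (2E)-3-(trifluoromethylsulfonyloxy)but-2-enoate
Product: 20 ethyl (3R,5S,9R,10S,13E)-3-(tert-butyldimethylsilyloxy)-ent-labda-7,13-dien-15-oate, via B-alkyl-9-BBN 19 (not isolated)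
Conditions: 9-BBN-H dimer, THF, rt → 50 °C; then 18, Pd(dppf)Cl2 (5 mol %), AsPh3, K3PO4 (3 M aq.), DMF, rt
Reagents that add atoms: none
Why: 9-BBN should hydroborate only the monosubstituted vinyl group (boron at C12) and the B-alkyl Suzuki–Miyaura coupling replaces the triflate with retention, so the 13E geometry is carried over from 18.

**Step 14**
Reactants: 20 ethyl (3R,5S,9R,10S,13E)-3-(tert-butyldimethylsilyloxy)-ent-labda-7,13-dien-15-oate
Product: 21 (3R,5S,9R,10S,13E)-3-(tert-butyldimethylsilyloxy)-ent-labda-7,13-dien-15-ol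
Conditions: i-Bu2AlH (2.5 equiv), CH2Cl2, −78 °C; aq. Rochelle salt
Reagents that add atoms: none
Why: Hydride reduction of the enoate should give the E allylic alcohol without touching the alkenes or the silyl ether.

**Step 15**
Reactants: 22 15-bromopentadecanoic acid
Product: 23 15-bromopentadecan-1-ol
Conditions: BH3·THF, THF, 0 °C → rt; H2O
Reagents that add atoms: none
Why: Borane reduces the carboxylic acid chemoselectively and leaves the primary bromide.

**Step 16**
Reactants: 23 15-bromopentadecan-1-ol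
Product: 24 (15-bromopentadecyloxy)(tert-butyl)dimethylsilane
Conditions: TBSCl, imidazole, DMF, rt
Reagents that add atoms: tert-butyldimethylsilyl chloride, CC(C)(C)[Si](C)(C)Cl
Why: Standard silylation of a primary alcohol gives a group that tolerates Grignard formation and is removed with the C3 silyl ether at the end.

**Step 17**
Reactants: 24 (15-bromopentadecyloxy)(tert-butyl)dimethylsilane; 22 15-bromopentadecanoic acid
Product: 27 30-(tert-butyldimethylsilyloxy)triacontanoic acid, via Grignard reagent 25 (not isolated), via chloromagnesium carboxylate 26 (not isolated)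
Conditions: 24, Mg, THF, 40 °C; 22, MeMgCl (1.0 equiv), THF, −20 °C; combine, Li2CuCl4 (3 mol %), −20 → 0 °C; 1 M HCl, 0 °C
Reagents that add atoms: none
Why: Copper-catalysed sp3–sp3 cross-coupling of a primary alkyl Grignard reagent with a primary bromide, with the acid masked as its magnesium carboxylate, should join the two C15 halves to the C30 chain.

**Step 18**
Reactants: 21 (3R,5S,9R,10S,13E)-3-(tert-butyldimethylsilyloxy)-ent-labda-7,13-dien-15-ol; 27 30-(tert-butyldimethylsilyloxy)triacontanoic acid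
Product: 28 (3R,5S,9R,10S,13E)-3-(tert-butyldimethylsilyloxy)-ent-labda-7,13-dien-15-yl 30-(tert-butyldimethylsilyloxy)triacontanoate
Conditions: EDC·HCl, DMAP, CH2Cl2, rt
Reagents that add atoms: none
Why: Steglich-type carbodiimide esterification of the only free hydroxyl group, a primary allylic alcohol, under conditions that do not ionise the allylic system.

**Step 19**
Reactants: 28 (3R,5S,9R,10S,13E)-3-(tert-butyldimethylsilyloxy)-ent-labda-7,13-dien-15-yl 30-(tert-butyldimethylsilyloxy)triacontanoate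
Product: 29 (3R,5S,9R,10S,13E)-3-hydroxy-ent-labda-7,13-dien-15-yl 30-hydroxytriacontanoate
Conditions: HF·pyridine, THF/pyridine, 0 °C → rt
Reagents that add atoms: none
Why: Buffered fluoride desilylation should cleave both silyl ethers without hydrolysing the allylic ester or isomerising the 7-ene.

**Compound list**
1 | methyl geranate, methyl (2E)-3,7-dimethylocta-2,6-dienoate | CC(C)=CCC/C(C)=C/C(=O)OC | starting material
2 | methyl (2E)-5-(5,5-dimethyl-1,2,4-trioxolan-3-yl)-3-methylpent-2-enoate (secondary ozonide) | COC(=O)/C=C(\C)CCC1OOC(C)(C)O1 | intermediate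
3 | methyl (2E)-3-methyl-6-oxohex-2-enoate | COC(=O)/C=C(\C)CCC=O | intermediate
4 | methyl (2E,6R)-6-[bis(isopinocampheyl)boryloxy]-3,7,7-trimethylnona-2,8-dienoate | COC(=O)/C=C(\C)CC[C@@H](OB([C@@H]1C[C@@H]2C[C@H]([C@H]1C)C2(C)C)[C@@H]1C[C@@H]2C[C@H]([C@H]1C)C2(C)C)C(C)(C)C=C | intermediate
5 | methyl (2E,6R)-6-hydroxy-3,7,7-trimethylnona-2,8-dienoate | COC(=O)/C=C(\C)CC[C@@H](O)C(C)(C)C=C | intermediate
6 | pent-1-en-3-one (ethyl vinyl ketone) | C=CC(=O)CC | starting material
7 | methyl (2E,6R,8E)-6-hydroxy-3,7,7-trimethyl-10-oxododeca-2,8-dienoate | COC(=O)/C=C(\C)CC[C@@H](O)C(C)(C)/C=C/C(=O)CC | intermediate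
8 | methyl (2E,6R,8E,10Z)-6,10-bis(tert-butyldimethylsilyloxy)-3,7,7-trimethyldodeca-2,8,10-trienoate | COC(=O)/C=C(\C)CC[C@@H](O[Si](C)(C)C(C)(C)C)C(C)(C)/C=C/C(O[Si](C)(C)C(C)(C)C)=C/C | intermediate
9 | (2E,6R,8E,10Z)-6,10-bis(tert-butyldimethylsilyloxy)-3,7,7-trimethyldodeca-2,8,10-trien-1-ol | OC/C=C(\C)CC[C@@H](O[Si](C)(C)C(C)(C)C)C(C)(C)/C=C/C(O[Si](C)(C)C(C)(C)C)=C/C | intermediate
10 | (2E,6R,8E,10Z)-6,10-bis(tert-butyldimethylsilyloxy)-3,7,7-trimethyldodeca-2,8,10-trienal | O=C/C=C(\C)CC[C@@H](O[Si](C)(C)C(C)(C)C)C(C)(C)/C=C/C(O[Si](C)(C)C(C)(C)C)=C/C | intermediate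
11 | (3R,5S,8S,9R,10R)-3,7-bis(tert-butyldimethylsilyloxy)-12,13,14,15,16-pentanor-ent-labd-6-en-11-al; trans-decalin, with C8 methyl, C9 formyl, C10 methyl and C3 oxygen on one face | C[C@@H]1C(O[Si](C)(C)C(C)(C)C)=C[C@@H]2C(C)(C)[C@H](O[Si](C)(C)C(C)(C)C)CC[C@@]2(C)[C@@H]1C=O | intermediate
12 | (3R,5S,8S,9R,10S)-3,7-bis(tert-butyldimethylsilyloxy)-13,14,15,16-tetranor-ent-labda-6,11-diene | C[C@@H]1C(O[Si](C)(C)C(C)(C)C)=C[C@@H]2C(C)(C)[C@H](O[Si](C)(C)C(C)(C)C)CC[C@@]2(C)[C@@H]1C=C | intermediate
13 | (3R,5S,8S,9R,10S)-3-(tert-butyldimethylsilyloxy)-13,14,15,16-tetranor-ent-labd-11-en-7-one (C8 methyl axial, cis to vinyl) | C[C@@H]1C(=O)C[C@@H]2C(C)(C)[C@H](O[Si](C)(C)C(C)(C)C)CC[C@@]2(C)[C@@H]1C=C | intermediate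
14 | (3R,5S,8R,9R,10S)-3-(tert-butyldimethylsilyloxy)-13,14,15,16-tetranor-ent-labd-11-en-7-one (C8 methyl equatorial, trans to vinyl) | C[C@H]1C(=O)C[C@@H]2C(C)(C)[C@H](O[Si](C)(C)C(C)(C)C)CC[C@@]2(C)[C@@H]1C=C | intermediate
15 | (3R,5S,7S,8R,9R,10S)-3-(tert-butyldimethylsilyloxy)-13,14,15,16-tetranor-ent-labd-11-en-7-ol (7-OH axial, anti to H-8) | C[C@H]1[C@@H](O)C[C@@H]2C(C)(C)[C@H](O[Si](C)(C)C(C)(C)C)CC[C@@]2(C)[C@@H]1C=C | intermediate
16 | (3R,5S,9R,10R)-3-(tert-butyldimethylsilyloxy)-13,14,15,16-tetranor-ent-labda-7,11-diene | CC1=CC[C@@H]2C(C)(C)[C@H](O[Si](C)(C)C(C)(C)C)CC[C@@]2(C)[C@@H]1C=C | intermediate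
17 | ethyl acetoacetate | CCOC(=O)CC(C)=O | starting material
18 | ethyl (2E)-3-(trifluoromethylsulfonyloxy)but-2-enoate | CCOC(=O)/C=C(\C)OS(=O)(=O)C(F)(F)F | intermediate
19 | 9-[(3R,5S,9R,10S)-3-(tert-butyldimethylsilyloxy)-13,14,15,16-tetranor-ent-labd-7-en-12-yl]-9-borabicyclo[3.3.1]nonane | CC1=CC[C@@H]2C(C)(C)[C@H](O[Si](C)(C)C(C)(C)C)CC[C@@]2(C)[C@@H]1CCB1C2CCCC1CCC2 | intermediate
20 | ethyl (3R,5S,9R,10S,13E)-3-(tert-butyldimethylsilyloxy)-ent-labda-7,13-dien-15-oate | CC1=CC[C@@H]2C(C)(C)[C@H](O[Si](C)(C)C(C)(C)C)CC[C@@]2(C)[C@@H]1CC/C(C)=C/C(=O)OCC | intermediate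
21 | (3R,5S,9R,10S,13E)-3-(tert-butyldimethylsilyloxy)-ent-labda-7,13-dien-15-ol | CC1=CC[C@@H]2C(C)(C)[C@H](O[Si](C)(C)C(C)(C)C)CC[C@@]2(C)[C@@H]1CC/C(C)=C/CO | intermediate
22 | 15-bromopentadecanoic acid | OC(=O)CCCCCCCCCCCCCCBr | starting material
23 | 15-bromopentadecan-1-ol | OCCCCCCCCCCCCCCCBr | intermediate
24 | (15-bromopentadecyloxy)(tert-butyl)dimethylsilane | CC(C)(C)[Si](C)(C)OCCCCCCCCCCCCCCCBr | intermediate
25 | [15-(tert-butyldimethylsilyloxy)pentadecyl]magnesium bromide | CC(C)(C)[Si](C)(C)OCCCCCCCCCCCCCCC[Mg]Br | intermediate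
26 | chloromagnesium 15-bromopentadecanoate | [O-]C(=O)CCCCCCCCCCCCCCBr.[Mg+2].[Cl-] | intermediate
27 | 30-(tert-butyldimethylsilyloxy)triacontanoic acid | OC(=O)CCCCCCCCCCCCCCCCCCCCCCCCCCCCCO[Si](C)(C)C(C)(C)C | intermediate
28 | (3R,5S,9R,10S,13E)-3-(tert-butyldimethylsilyloxy)-ent-labda-7,13-dien-15-yl 30-(tert-butyldimethylsilyloxy)triacontanoate | CC1=CC[C@@H]2C(C)(C)[C@H](O[Si](C)(C)C(C)(C)C)CC[C@@]2(C)[C@@H]1CC/C(C)=C/COC(=O)CCCCCCCCCCCCCCCCCCCCCCCCCCCCCO[Si](C)(C)C(C)(C)C | intermediate
29 | (3R,5S,9R,10S,13E)-3-hydroxy-ent-labda-7,13-dien-15-yl 30-hydroxytriacontanoate | CC1=CC[C@@H]2C(C)(C)[C@H](O)CC[C@@]2(C)[C@@H]1CC/C(C)=C/COC(=O)CCCCCCCCCCCCCCCCCCCCCCCCCCCCCO | target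

**Step count and risks**
Total: 19 steps. Longest linear sequence: 15 steps (steps 1–11, 13, 14, 18, 19).

Step 7. The cycloaddition may run through the exo approach of the formyl group (cis fusion) or through the chair with axial C3–OTBS. It may also be slow because the siloxy donor is not aligned with the enal, and the enol ether may be lost to adventitious acid at the temperature needed. Fallback: from 8, CsF and PhNTf2 in DME should exchange the silyl enol ether for the acid-stable dienyl triflate methyl (2E,6R,8E,10Z)-6-(tert-butyldimethylsilyloxy)-3,7,7-trimethyl-10-(trifluoromethylsulfonyloxy)dodeca-2,8,10-trienoate F1. Reduction with i-Bu2AlH gives the allylic alcohol F2 and MnO2 the trienal F3. Because no silyl enol ether is present, the cycloaddition can then be run as a Lewis-acid-promoted, endo-selective reaction (Me2AlCl, CH2Cl2, −78 → −20 °C) to the trans-fused enol triflate aldehyde F4. Wittig methylenation gives the vinyl compound F5, and LiOH in THF/MeOH cleaves the enol triflate at sulfur and equilibrates C8, which comes back to the route at 14.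

Step 11. The elimination may take the axial H-6 instead of H-8 (regiochemistry), or the alkoxysulfonium may be displaced without elimination. Fallback: from 14, Tf2O with 2,6-di-tert-butyl-4-methylpyridine under equilibrating conditions should give the more substituted enol triflate (3R,5S,9S,10R)-3-(tert-butyldimethylsilyloxy)-7-(trifluoromethylsulfonyloxy)-13,14,15,16-tetranor-ent-labda-7,11-diene F6. Here the regiochemistry is set by enol stability and not by the reach of an anti proton. Reduction with Pd(OAc)2, PPh3, HCO2H and Bu3N in DMF then replaces the triflate by hydrogen and comes back to the route at 16.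

Step 3. Turnover at the vinyl group next to the quaternary carbon may be low, and the enone partner may be used up by self-metathesis. Fallback: from 5, TBSCl and imidazole give the silyl ether methyl (2E,6R)-6-(tert-butyldimethylsilyloxy)-3,7,7-trimethylnona-2,8-dienoate F7. Lemieux–Johnson cleavage (OsO4 cat., NaIO4, 2,6-lutidine, dioxane/H2O) of the terminal vinyl group, selective over the deactivated enoate, gives the aldehyde methyl (2E,6R)-6-(tert-butyldimethylsilyloxy)-3,7,7-trimethyl-8-oxooct-2-enoate F8. Horner–Wadsworth–Emmons reaction with diethyl (2-oxobutyl)phosphonate (LiCl, i-Pr2NEt, MeCN) gives the E enone methyl (2E,6R,8E)-6-(tert-butyldimethylsilyloxy)-3,7,7-trimethyl-10-oxododeca-2,8-dienoate F9. TBSOTf and Et3N then form the silyl dienol ether and come back to the route at 8.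

**Further compounds**
F1 | step 7 | methyl (2E,6R,8E,10Z)-6-(tert-butyldimethylsilyloxy)-3,7,7-trimethyl-10-(trifluoromethylsulfonyloxy)dodeca-2,8,10-trienoate | COC(=O)/C=C(\C)CC[C@@H](O[Si](C)(C)C(C)(C)C)C(C)(C)/C=C/C(OS(=O)(=O)C(F)(F)F)=C/C
F2 | step 7 | (2E,6R,8E,10Z)-6-(tert-butyldimethylsilyloxy)-3,7,7-trimethyl-10-(trifluoromethylsulfonyloxy)dodeca-2,8,10-trien-1-ol | OC/C=C(\C)CC[C@@H](O[Si](C)(C)C(C)(C)C)C(C)(C)/C=C/C(OS(=O)(=O)C(F)(F)F)=C/C
F3 | step 7 | (2E,6R,8E,10Z)-6-(tert-butyldimethylsilyloxy)-3,7,7-trimethyl-10-(trifluoromethylsulfonyloxy)dodeca-2,8,10-trienal | O=C/C=C(\C)CC[C@@H](O[Si](C)(C)C(C)(C)C)C(C)(C)/C=C/C(OS(=O)(=O)C(F)(F)F)=C/C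
F4 | step 7 | (3R,5S,8S,9R,10R)-3-(tert-butyldimethylsilyloxy)-7-(trifluoromethylsulfonyloxy)-12,13,14,15,16-pentanor-ent-labd-6-en-11-al | C[C@@H]1C(OS(=O)(=O)C(F)(F)F)=C[C@@H]2C(C)(C)[C@H](O[Si](C)(C)C(C)(C)C)CC[C@@]2(C)[C@@H]1C=O
F5 | step 7 | (3R,5S,8S,9R,10S)-3-(tert-butyldimethylsilyloxy)-7-(trifluoromethylsulfonyloxy)-13,14,15,16-tetranor-ent-labda-6,11-diene | C[C@@H]1C(OS(=O)(=O)C(F)(F)F)=C[C@@H]2C(C)(C)[C@H](O[Si](C)(C)C(C)(C)C)CC[C@@]2(C)[C@@H]1C=C
F6 | step 11 | (3R,5S,9S,10R)-3-(tert-butyldimethylsilyloxy)-7-(trifluoromethylsulfonyloxy)-13,14,15,16-tetranor-ent-labda-7,11-diene | CC1=C(OS(=O)(=O)C(F)(F)F)C[C@@H]2C(C)(C)[C@H](O[Si](C)(C)C(C)(C)C)CC[C@@]2(C)[C@@H]1C=C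
F7 | step 3 | methyl (2E,6R)-6-(tert-butyldimethylsilyloxy)-3,7,7-trimethylnona-2,8-dienoate | COC(=O)/C=C(\C)CC[C@@H](O[Si](C)(C)C(C)(C)C)C(C)(C)C=C
F8 | step 3 | methyl (2E,6R)-6-(tert-butyldimethylsilyloxy)-3,7,7-trimethyl-8-oxooct-2-enoate | COC(=O)/C=C(\C)CC[C@@H](O[Si](C)(C)C(C)(C)C)C(C)(C)C=O
F9 | step 3 | methyl (2E,6R,8E)-6-(tert-butyldimethylsilyloxy)-3,7,7-trimethyl-10-oxododeca-2,8-dienoate | COC(=O)/C=C(\C)CC[C@@H](O[Si](C)(C)C(C)(C)C)C(C)(C)/C=C/C(=O)CC
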